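The 10-membered ring is opened between the ring D benzylic CH(CH3) carbon and the neighbouring methine. That benzylic carbon sits para to the ring B phenol oxygen, and the methine is α to the carbon that becomes the aryl-bearing alkene carbon (an aldehyde carbon at the key stage). One operation therefore closes the macrocycle and sets both centres: an aldehyde enamine adds to the exocyclic carbon of a naphthoquinone methide released from a racemic 4-(1-hydroxyethyl)-1-naphthol. The precursor is that naphthol carbinol, tied through the diaryl ether and the ring A ketone to a (R)-3-methyl-5-oxopentanoyl chain; ring D, the ring C quinone methide and the dihydroxyphenyl ring are added afterwards.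

Key step: step 14

Assumption: the target is taken to be the stable tautomer of its phenalenone core, with the enolisable ring D methine in its preferred trans relation to the benzylic methyl group, so that the acidic last step can only keep or restore that centre.
Locants: in the Why lines the naphthalene carbons are numbered as in 11 (C1 and C3 oxygenated, C4 the carbon that receives the two-carbon side chain, C5 its peri carbon, C6 and C8 methoxylated).

Step 1
Reactants: 1 methyl hydrogen (R)-3-methylglutarate
Product: 3 (R)-4-methyltetrahydro-2H-pyran-2-one, via methyl (R)-5-hydroxy-3-methylpentanoate 2 (not isolated)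
Conditions: BH3·SMe2, THF, 0 °C to rt; H2O; TsOH·H2O (cat.), toluene, rt
Reagents that add atoms: none
Why: Chemoselective borane reduction of the acid beside the methyl ester and acid-catalysed lactonisation leave the stereocentre untouched and fix the roles of the two ends, the former ester carbon (lactone carbonyl) becoming the ring A ketone and the former acid carbon the aldehyde, which is the assignment that turns the (R) centre of 1 into the required methyl-bearing centre (the reverse assignment would give its mirror image).

Step 2
Reactants: 3 (R)-4-methyltetrahydro-2H-pyran-2-one; 4 1-fluoro-3-methoxybenzene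
Product: 6 (R)-1-(2-fluoro-6-methoxyphenyl)-5-hydroxy-3-methylpentan-1-one, via 2-fluoro-6-methoxyphenyllithium 5 (not isolated)
Conditions: 4, nBuLi, THF, −78 °C; then 3, −78 °C; H2O
Reagents that add atoms: none
Why: Directed ortho-lithiation between fluorine and methoxy gives the aryllithium, which opens the lactone by acyl substitution, the lithium lactolate and the hindered di-ortho-substituted ketone resisting a second addition and the low temperature preventing benzyne formation.

Step 3
Reactants: 6 (R)-1-(2-fluoro-6-methoxyphenyl)-5-hydroxy-3-methylpentan-1-one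
Product: 7 (R)-5-(tert-butyldimethylsilyloxy)-1-(2-fluoro-6-methoxyphenyl)-3-methylpentan-1-one
Conditions: TBSCl, imidazole, DMF, rt
Reagents that add atoms: tert-butyldimethylsilyl chloride, CC(C)(C)[Si](C)(C)Cl
Why: Routine silylation of the primary alcohol (the open-chain form drains the lactol equilibrium) masks the future aldehyde for the basic ether-forming step.

Step 4
Reactants: 8 3,5-dimethoxyphenylacetic acid
Product: 10 ethyl 4-(3,5-dimethoxyphenyl)-3-oxobutanoate, via acyl imidazolide 9 (not isolated)
Conditions: CDI, THF, rt; then KO2CCH2CO2Et, MgCl2, Et3N, MeCN, rt to 45 °C; 1 M HCl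
Reagents that add atoms: potassium ethyl malonate, CCOC(=O)CC(=O)[O-].[K+]
Why: Masamune–Brooks homologation (acyl imidazolide plus magnesium malonate half-ester, then decarboxylation) is a standard two-carbon extension of an arylacetic acid to the β-keto ester.

Step 5
Reactants: 10 ethyl 4-(3,5-dimethoxyphenyl)-3-oxobutanoate
Product: 11 6,8-dimethoxynaphthalene-1,3-diol
Conditions: MeSO3H, 0 °C to rt; ice-water
Reagents that add atoms: none
Why: Intramolecular Friedel–Crafts acylation by the β-keto ester, the classical naphthalene-1,3-diol synthesis, can only close at one of the two equivalent ring positions next to the side chain, each ortho and para to a methoxy group.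

Step 6
Reactants: 11 6,8-dimethoxynaphthalene-1,3-diol
Product: 12 2,4-dihydroxy-5,7-dimethoxynaphthalene-1-carbaldehyde
Conditions: POCl3 (1.1 equiv), DMF, MeCN, −10 °C to rt; then H2O, 40 °C
Reagents that add atoms: N,N-dimethylformamide, CN(C)C=O
Why: Vilsmeier–Haack formylation should go to C4, the only α position that is ortho to one free hydroxyl and para to the other, in preference to the flanked C2 and to the less activated methoxylated ring.

Step 7
Reactants: 12 2,4-dihydroxy-5,7-dimethoxynaphthalene-1-carbaldehyde
Product: 13 4-(allyloxy)-2-hydroxy-5,7-dimethoxynaphthalene-1-carbaldehyde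
Conditions: allyl bromide (1.05 equiv), K2CO3 (1.1 equiv), DMF, rt
Reagents that add atoms: allyl bromide, C=CCBr
Why: Williamson etherification with one equivalent of base takes the hydroxyl para to the formyl group, which is the more acidic one and is not held in the hydrogen bond that deactivates the ortho hydroxyl, as in 2,4-dihydroxybenzaldehyde.

Step 8
Reactants: 13 4-(allyloxy)-2-hydroxy-5,7-dimethoxynaphthalene-1-carbaldehyde
Product: 14 rac-4-(allyloxy)-1-(1-hydroxyethyl)-5,7-dimethoxynaphthalen-2-ol
Conditions: MeMgBr (2.5 equiv), THF, −78 to 0 °C; aq. work-up at pH 7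
Reagents that add atoms: methylmagnesium bromide, C[Mg]Br
Why: Grignard addition to the magnesium phenoxide of the salicylaldehyde-type aldehyde gives the carbinol as a racemate, which suffices because this centre is erased when the quinone methide forms.

Step 9
Reactants: 14 rac-4-(allyloxy)-1-(1-hydroxyethyl)-5,7-dimethoxynaphthalen-2-ol
Product: 16 rac-4-(allyloxy)-1-[1-(tert-butyldimethylsilyloxy)ethyl]-5,7-dimethoxynaphthalen-2-ol, via bis-silyl ether 15 (not isolated)
Conditions: TBSCl (2.5 equiv), imidazole, DMF, rt; then K2CO3, MeOH, 0 °C to rt
Reagents that add atoms: tert-butyldimethylsilyl chloride, CC(C)(C)[Si](C)(C)Cl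
Why: Exhaustive silylation and selective methanolysis of the much more labile aryl silyl ether leave the phenol free and the benzylic oxygen capped, so that the phenoxide of the next step cannot expel it as an ortho-quinone methide.

Step 10
Reactants: 7 (R)-5-(tert-butyldimethylsilyloxy)-1-(2-fluoro-6-methoxyphenyl)-3-methylpentan-1-one; 16 rac-4-(allyloxy)-1-[1-(tert-butyldimethylsilyloxy)ethyl]-5,7-dimethoxynaphthalen-2-ol
Product: 17 bis-silylated diaryl ether ketone (3R; both epimers at the silyloxyethyl carbon)
Conditions: Cs2CO3, DMSO, 90–100 °C
Reagents that add atoms: none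
Why: Nucleophilic aromatic substitution of the fluoride ortho to the ketone by an unchelated naphthoxide forms the diaryl ether, with no aldehyde present and both alcohols silylated so that only one nucleophile and one electrophile are on offer.

Step 11
Reactants: 17 bis-silylated diaryl ether ketone
Product: 18 diaryl ether keto diol (3R; carbinol epimers)
Conditions: TBAF (2.5 equiv), THF, 0 °C to rt; H2O
Reagents that add atoms: none
Why: Fluoride-induced desilylation frees the primary alcohol and the benzylic carbinol together, while the allyl ether on the naphthol oxygen keeps that carbinol from ionising.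

Step 12
Reactants: 18 diaryl ether keto diol
Product: 19 O-allyl keto aldehyde carbinol (3R; carbinol epimers)
Conditions: TEMPO (10 mol%), PhI(OAc)2 (1.1 equiv), CH2Cl2, rt
Reagents that add atoms: none
Why: The TEMPO/PhI(OAc)2 oxoammonium oxidation takes the primary alcohol to the aldehyde in preference to the di-ortho-substituted secondary benzylic alcohol and tolerates arenes that carry no free phenol.

Step 13
Reactants: 19 O-allyl keto aldehyde carbinol
Product: 20 (3R)-5-[2-({4-hydroxy-1-(1-hydroxyethyl)-5,7-dimethoxynaphthalen-2-yl}oxy)-6-methoxyphenyl]-3-methyl-5-oxopentanal (carbinol epimers)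
Conditions: Pd(PPh3)4 (5 mol%), PhNHMe (3 equiv), THF, rt; used at once
Reagents that add atoms: none
Why: Tsuji–Trost allyl transfer from the aryl allyl ether to N-methylaniline at zerovalent palladium frees the naphthol without acid, strong base or hydride, so the aldehyde and the now ionisable para-hydroxybenzylic carbinol survive.

Step 14
Reactants: 20 naphthol carbinol keto aldehyde
Product: 22 macrocyclic aldehyde (10-membered ring; benzylic carbon R; formyl-bearing methine R; chain methyl carbon S), via quinone methide 21 (not isolated)
Conditions: (S)-2-[diphenyl(trimethylsilyloxy)methyl]pyrrolidine (20 mol%), (PhO)2P(O)OH (10 mol%), CH2Cl2, 0.002 M by slow addition of 20, rt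
Reagents that add atoms: none
Why: Proposed new method: the acid dehydrates the para-hydroxybenzylic carbinol to the planar naphthoquinone methide 21 (both carbinol epimers converge), the amine condenses only with the aldehyde, and the enamine α-carbon adds to the exocyclic methide carbon, after which ring B rearomatises and hydrolysis of the iminium ion returns the catalyst. The closest known reaction is the intermolecular diarylprolinol-silyl-ether-catalysed 1,6-addition of aldehydes to para-quinone methides; new here are the transient alkyl-substituted methide and the ring size. The 10-membered ring closes in a 10-endo-trig mode with respect to the methide double bond, the enamine double bond lying outside the ring. The methine centre is set by the catalyst, whose silyloxydiphenylmethyl group blocks one enamine face so that the (S) catalyst should give the (R) methine as in related Michael additions, and this centre stays correctable by enolisation. The benzylic centre follows from the methide face that the tethered enamine can reach, which the short tether and the resident (R)-methyl centre should narrow to one, the (S) catalyst being taken as the matched case. The step needs intramolecular C-alkylation to beat oligomerisation, arene alkylation by the methoxylated ring and tautomerisation to the vinylnaphthol, which high dilution, the far higher nucleophilicity of the enamine and the reversible protonation of the vinylnaphthol under the acid should secure.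

Step 15
Reactants: 22 macrocyclic aldehyde
Product: 23 O-silylated macrocyclic aldehyde
Conditions: TBSCl, imidazole, DMF, rt to 40 °C
Reagents that add atoms: tert-butyldimethylsilyl chloride, CC(C)(C)[Si](C)(C)Cl
Why: Silylation shields the electron-rich naphthol from the aryllithium and from the periodinane of the next two steps, imidazole being too weak a base to harm the aldehyde.

Step 16
Reactants: 23 O-silylated macrocyclic aldehyde; 24 1,3-dimethoxybenzene
Product: 26 macrocyclic 2,6-dimethoxyphenyl carbinol (both carbinol epimers), via 2,6-dimethoxyphenyllithium 25 (not isolated)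
Conditions: 24, nBuLi, THF, 0 °C to rt; then 23 (1.5 equiv of aryllithium), THF, −78 °C; H2O
Reagents that add atoms: none
Why: Directed ortho-lithiation of the resorcinol diether at C2 and 1,2-addition to the aldehyde, which at −78 °C reacts far faster than the twisted, di-ortho-substituted and enolisable ring A ketone, install ring E, the new carbinol centre being removed in the next step.

Step 17
Reactants: 26 macrocyclic 2,6-dimethoxyphenyl carbinol
Product: 27 macrocyclic 2,6-dimethoxyphenyl ketone
Conditions: Dess–Martin periodinane, CH2Cl2, 0 °C to rt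
Reagents that add atoms: none
Why: Dess–Martin oxidation of the secondary benzylic alcohol gives the aryl ketone under near-neutral conditions that leave the silyl ether, the methyl ethers and the ring A ketone alone.

Step 18
Reactants: 27 macrocyclic 2,6-dimethoxyphenyl ketone
Product: 29 CNP0225737.1 (target), via hexaphenol diketone 28 (not isolated)
Conditions: BBr3 (12 equiv), CH2Cl2, −78 °C to rt; H2O; then TFA, CH2Cl2, rt, under argon
Reagents that add atoms: none
Why: BBr3 cleaves the five aryl methyl ethers and the silyl ether, after which the freed naphthalene-6,8-diol ring attacks the protonated ring E ketone at the peri carbon C5 (intramolecular Friedel–Crafts cyclodehydration closing six-membered ring D) and the resulting para-hydroxy tertiary benzylic alcohol loses water to the quinone methide with C8 as the carbonyl, as in fuchsone and fluorone syntheses, while the methine, now vinylogously enolisable, keeps or regains the trans relation to the benzylic methyl group.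

Compound list
1 | methyl hydrogen (R)-3-methylglutarate | C[C@H](CC(=O)O)CC(=O)OC | starting material
2 | methyl (R)-5-hydroxy-3-methylpentanoate | C[C@H](CCO)CC(=O)OC | intermediate
3 | (R)-4-methyltetrahydro-2H-pyran-2-one | C[C@@H]1CCOC(=O)C1 | intermediate
4 | 1-fluoro-3-methoxybenzene | COc1cccc(F)c1 | starting material
5 | 2-fluoro-6-methoxyphenyllithium | [Li]c1c(F)cccc1OC | intermediate
6 | (R)-1-(2-fluoro-6-methoxyphenyl)-5-hydroxy-3-methylpentan-1-one | COc1cccc(F)c1C(=O)C[C@H](C)CCO | intermediate
7 | (R)-5-(tert-butyldimethylsilyloxy)-1-(2-fluoro-6-methoxyphenyl)-3-methylpentan-1-one | COc1cccc(F)c1C(=O)C[C@H](C)CCO[Si](C)(C)C(C)(C)C | intermediate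
8 | 3,5-dimethoxyphenylacetic acid | COc1cc(OC)cc(CC(=O)O)c1 | starting material
9 | 2-(3,5-dimethoxyphenyl)-1-(1H-imidazol-1-yl)ethan-1-one (acyl imidazolide) | COc1cc(OC)cc(CC(=O)n2ccnc2)c1 | intermediate
10 | ethyl 4-(3,5-dimethoxyphenyl)-3-oxobutanoate | CCOC(=O)CC(=O)Cc1cc(OC)cc(OC)c1 | intermediate
11 | 6,8-dimethoxynaphthalene-1,3-diol | COc1cc(OC)c2c(O)cc(O)cc2c1 | intermediate
12 | 2,4-dihydroxy-5,7-dimethoxynaphthalene-1-carbaldehyde | COc1cc(OC)c2c(O)cc(O)c(C=O)c2c1 | intermediate
13 | 4-(allyloxy)-2-hydroxy-5,7-dimethoxynaphthalene-1-carbaldehyde | COc1cc(OC)c2c(OCC=C)cc(O)c(C=O)c2c1 | intermediate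
14 | rac-4-(allyloxy)-1-(1-hydroxyethyl)-5,7-dimethoxynaphthalen-2-ol | COc1cc(OC)c2c(OCC=C)cc(O)c(C(C)O)c2c1 | intermediate
15 | rac-4-(allyloxy)-2-(tert-butyldimethylsilyloxy)-1-[1-(tert-butyldimethylsilyloxy)ethyl]-5,7-dimethoxynaphthalene (bis-silyl ether) | COc1cc(OC)c2c(OCC=C)cc(O[Si](C)(C)C(C)(C)C)c(C(C)O[Si](C)(C)C(C)(C)C)c2c1 | intermediate
16 | rac-4-(allyloxy)-1-[1-(tert-butyldimethylsilyloxy)ethyl]-5,7-dimethoxynaphthalen-2-ol | COc1cc(OC)c2c(OCC=C)cc(O)c(C(C)O[Si](C)(C)C(C)(C)C)c2c1 | intermediate
17 | (3R)-5-(tert-butyldimethylsilyloxy)-1-[2-({4-allyloxy-1-[1-(tert-butyldimethylsilyloxy)ethyl]-5,7-dimethoxynaphthalen-2-yl}oxy)-6-methoxyphenyl]-3-methylpentan-1-one (epimers at the silyloxyethyl carbon) | COc1cc(OC)c2c(OCC=C)cc(Oc3cccc(OC)c3C(=O)C[C@H](C)CCO[Si](C)(C)C(C)(C)C)c(C(C)O[Si](C)(C)C(C)(C)C)c2c1 | intermediate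
18 | (3R)-1-[2-({4-allyloxy-1-(1-hydroxyethyl)-5,7-dimethoxynaphthalen-2-yl}oxy)-6-methoxyphenyl]-5-hydroxy-3-methylpentan-1-one (carbinol epimers) | COc1cc(OC)c2c(OCC=C)cc(Oc3cccc(OC)c3C(=O)C[C@H](C)CCO)c(C(C)O)c2c1 | intermediate
19 | (3R)-5-[2-({4-allyloxy-1-(1-hydroxyethyl)-5,7-dimethoxynaphthalen-2-yl}oxy)-6-methoxyphenyl]-3-methyl-5-oxopentanal (carbinol epimers) | COc1cc(OC)c2c(OCC=C)cc(Oc3cccc(OC)c3C(=O)C[C@H](C)CC=O)c(C(C)O)c2c1 | intermediate
20 | (3R)-5-[2-({4-hydroxy-1-(1-hydroxyethyl)-5,7-dimethoxynaphthalen-2-yl}oxy)-6-methoxyphenyl]-3-methyl-5-oxopentanal (carbinol epimers; key-step precursor) | COc1cc(OC)c2c(O)cc(Oc3cccc(OC)c3C(=O)C[C@H](C)CC=O)c(C(C)O)c2c1 | intermediate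
21 | (3R)-5-{2-[(1-ethylidene-5,7-dimethoxy-4-oxo-1,4-dihydronaphthalen-2-yl)oxy]-6-methoxyphenyl}-3-methyl-5-oxopentanal (naphthoquinone methide, either alkene geometry) | CC=C1C(Oc2cccc(OC)c2C(=O)C[C@H](C)CC=O)=CC(=O)c2c(OC)cc(OC)cc12 | intermediate
22 | macrocyclic aldehyde: 10-membered ring through the ring A ketone, the diaryl ether oxygen, naphthalene C3 and C4, the benzylic CH(CH3) (R), the formyl-bearing methine (R), the chain CH(CH3) (S) and CH2; free C1 naphthol, three methoxy groups | C[C@H]1CC(=O)c2c(OC)cccc2Oc2cc(O)c3c(OC)cc(OC)cc3c2[C@H](C)[C@@H]1C=O | intermediate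
23 | tert-butyldimethylsilyl ether of 22 at the naphthol oxygen | C[C@H]1CC(=O)c2c(OC)cccc2Oc2cc(O[Si](C)(C)C(C)(C)C)c3c(OC)cc(OC)cc3c2[C@H](C)[C@@H]1C=O | intermediate
24 | 1,3-dimethoxybenzene | COc1cccc(OC)c1 | starting material
25 | 2,6-dimethoxyphenyllithium | [Li]c1c(OC)cccc1OC | intermediate
26 | macrocyclic (2,6-dimethoxyphenyl)carbinol from 23 (epimers at the new carbinol carbon) | C[C@H]1CC(=O)c2c(OC)cccc2Oc2cc(O[Si](C)(C)C(C)(C)C)c3c(OC)cc(OC)cc3c2[C@H](C)[C@@H]1C(O)c1c(OC)cccc1OC | intermediate
27 | macrocyclic 2,6-dimethoxyphenyl ketone | C[C@H]1CC(=O)c2c(OC)cccc2Oc2cc(O[Si](C)(C)C(C)(C)C)c3c(OC)cc(OC)cc3c2[C@H](C)[C@@H]1C(=O)c1c(OC)cccc1OC | intermediate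
28 | hexaphenol diketone (all methyl and silyl ethers of 27 cleaved) | C[C@H]1CC(=O)c2c(O)cccc2Oc2cc(O)c3c(O)cc(O)cc3c2[C@H](C)[C@@H]1C(=O)c1c(O)cccc1O | intermediate
29 | CNP0225737.1 | C[C@H]1CC(=O)c2c(O)cccc2Oc2cc(O)c3c4c2[C@H](C)[C@@H]1C(c1c(O)cccc1O)=C4C(O)=CC3=O | target

Total steps: 18. Longest linear sequence: 15 steps (8 to 29, steps 4–18); the ring A branch (steps 1–3) joins at step 10.

Steps most likely to fail

1. Step 14. The macrocyclic ring closure may lose to oligomerisation, or the enamine may reach the wrong face of the methide and give the epimeric benzylic centre. Fallback with known chemistry, setting out from 6 and 14 and returning at 22: the carbon–carbon bond is made between two molecules and the ring is closed at the diaryl ether instead.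
   - Oxidation of 6 (TEMPO, PhI(OAc)2) gives (R)-5-(2-fluoro-6-methoxyphenyl)-3-methyl-5-oxopentanal F1.
   - Diarylprolinol silyl ether catalysis with a carboxylic acid adds the enamine of F1 to the ortho-quinone methide that 14 releases through its free C3 hydroxyl, a known formal cycloaddition of aldehydes with ortho-hydroxybenzyl alcohols. The catalyst enantiomer is chosen for the (R) benzylic centre. The product is the trans-disposed naphthopyran lactol F2.
   - The lactol opens to the phenoxide under Cs2CO3 in DMSO at high dilution and closes the 10-membered ring by intramolecular nucleophilic aromatic substitution of the fluoride, giving the O-allyl macrocyclic aldehyde F3.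
   - Allyl transfer with Pd(PPh3)4 and PhNHMe then gives 22.

2. Step 10. Substitution at the fluoride may be too slow because the ketone is twisted out of conjugation, so that silyl loss or enolate chemistry takes over at the temperature needed. Fallback, setting out from 3 and 16 and returning at 17: the ether is made by copper catalysis instead.
   - 1-Bromo-3-methoxybenzene is lithiated between bromine and methoxy with LiN(iPr)2 at −78 °C and added to 3, giving (R)-1-(2-bromo-6-methoxyphenyl)-5-hydroxy-3-methylpentan-1-one F4.
   - Silylation with TBSCl and imidazole gives its silyl ether F5.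
   - An Ullmann-type coupling of F5 with 16 (CuI, picolinic acid, K3PO4, DMSO, 90 °C), a system suited to ortho-substituted partners and helped by the ortho carbonyl group, gives 17.

3. Step 18. Ring closure onto the hydrogen-bonded dihydroxyphenyl ketone may stall, or the polyphenol may decompose or condense further under the strong Lewis acid. Fallback, setting out from 26 and returning at 29: ring D is closed by alkylation and the oxidation level is adjusted afterwards.
   - TFA in CH2Cl2 at 0 °C ionises the carbinol of 26 to the 2,6-dimethoxybenzylic cation, which alkylates the peri carbon C5 (Friedel–Crafts alkylation) and gives the ring D closed diarylmethine F6.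
   - BBr3 cleaves the ethers to the leuco hexaphenol F7.
   - One equivalent of DDQ removes the para-hydroxy diarylmethine hydrogen, the usual leuco-to-quinone-methide dehydrogenation, and gives 29.

Further compounds
F1 | step 14 | (R)-5-(2-fluoro-6-methoxyphenyl)-3-methyl-5-oxopentanal | COc1cccc(F)c1C(=O)C[C@H](C)CC=O
F2 | step 14 | naphthopyran lactol from 14 and F1 (trans at the benzylic and adjacent carbons, lactol anomers) | C[C@@H](CC(=O)c1c(F)cccc1OC)[C@H]1C(O)Oc2cc(OCC=C)c3c(OC)cc(OC)cc3c2[C@@H]1C
F3 | step 14 | O-allyl ether of macrocyclic aldehyde 22 | C[C@H]1CC(=O)c2c(OC)cccc2Oc2cc(OCC=C)c3c(OC)cc(OC)cc3c2[C@H](C)[C@@H]1C=O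
F4 | step 10 | (R)-1-(2-bromo-6-methoxyphenyl)-5-hydroxy-3-methylpentan-1-one | COc1cccc(Br)c1C(=O)C[C@H](C)CCO
F5 | step 10 | (R)-1-(2-bromo-6-methoxyphenyl)-5-(tert-butyldimethylsilyloxy)-3-methylpentan-1-one | COc1cccc(Br)c1C(=O)C[C@H](C)CCO[Si](C)(C)C(C)(C)C
F6 | step 18 | ring D closed diarylmethine (sp3 carbon bearing the 2,6-dimethoxyphenyl group, methyl and silyl ethers intact) | C[C@H]1CC(=O)c2c(OC)cccc2Oc2cc(O[Si](C)(C)C(C)(C)C)c3c4c2[C@H](C)[C@@H]1C(c1c(OC)cccc1OC)c4c(OC)cc3OC
F7 | step 18 | leuco hexaphenol (dihydro form of 29) | C[C@H]1CC(=O)c2c(O)cccc2Oc2cc(O)c3c4c2[C@H](C)[C@@H]1C(c1c(O)cccc1O)c4c(O)cc3O
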